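**Retrosynthetic overview**
- Target 17 ⇐ benzyl ether 16; the erythro diol ⇐ aryl 1,2-dione 14 by a catalyst-controlled double transfer hydrogenation; 14 ⇐ aryl propyne 13.
- Ring A is bought. Ring B (benzene) and the dihydrofuran ring are made together: 13 ⇐ pyridazinyl ether 11 by an intramolecular alkyne–pyridazine [4+2] cycloaddition with loss of N2.
- 11 ⇐ alcohol 6 + chloropyridazine 9 (SNAr); 9 ⇐ 3,6-dichloro-4-methoxypyridazine + propyne.
- 6 ⇐ aldehyde 2 + (R)-butynyl mesylate 4 (anti-selective propargylation sets C2 and C3).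

Assumption: propyne is used as its commercial THF solution; the minor syn isomer of step 3 and any C3-coupled isomer of step 4 are removed by chromatography.

**Step 1**
Reactants: 1 3-hydroxy-4,5-dimethoxybenzaldehyde
Product: 2 3-(benzyloxy)-4,5-dimethoxybenzaldehyde
Conditions: BnBr (1.1 equiv), K2CO3, DMF, rt
Reagents that add atoms: benzyl bromide, BrCc1ccccc1
Why: Williamson ether synthesis masks the phenol, which would otherwise consume Et2Zn in step 3 and compete as a nucleophile in step 5.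

**Step 2**
Reactants: 3 (R)-but-3-yn-2-ol
Product: 4 (R)-but-3-yn-2-yl methanesulfonate
Conditions: MsCl, Et3N, CH2Cl2, −78 → 0 °C
Reagents that add atoms: methanesulfonyl chloride, CS(=O)(=O)Cl
Why: O-sulfonylation forms only the O–S bond, so the stereocentre keeps its R configuration.

**Step 3**
Reactants: 2 3-(benzyloxy)-4,5-dimethoxybenzaldehyde; 4 (R)-but-3-yn-2-yl methanesulfonate
Product: 6 (1S,2S)-1-[3-(benzyloxy)-4,5-dimethoxyphenyl]-2-methylbut-3-yn-1-ol, via allenylzinc reagent 5 (not isolated)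
Conditions: Pd(OAc)2 (5 mol %), PPh3 (5 mol %), Et2Zn (3 equiv), THF, −78 → −20 °C
Reagents that add atoms: none
Why: Marshall propargylation: zerovalent palladium opens 4 by anti SN2' oxidative addition, transmetalation gives allenylzinc 5, and its cyclic SE2' addition to the aldehyde forms the methyl-bearing carbon with net inversion (R → S) and places aryl anti to methyl, giving the anti (1S,2S) alcohol.

**Step 4**
Reactants: 7 3,6-dichloro-4-methoxypyridazine; 8 propyne
Product: 9 3-chloro-4-methoxy-6-(prop-1-yn-1-yl)pyridazine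
Conditions: PdCl2(PPh3)2 (3 mol %), CuI (5 mol %), Et3N, THF, 8 (1.1 equiv), 45 °C, sealed vessel
Reagents that add atoms: none
Why: Sonogashira coupling; oxidative addition is expected at C6, because the C3–Cl bond is hindered and made electron-richer by the ortho methoxy group (regiochemistry checked by HMBC from H5 to the alkynyl carbon).

**Step 5**
Reactants: 6 (1S,2S)-1-[3-(benzyloxy)-4,5-dimethoxyphenyl]-2-methylbut-3-yn-1-ol; 9 3-chloro-4-methoxy-6-(prop-1-yn-1-yl)pyridazine
Product: 11 3-{[(1S,2S)-1-[3-(benzyloxy)-4,5-dimethoxyphenyl]-2-methylbut-3-yn-1-yl]oxy}-4-methoxy-6-(prop-1-yn-1-yl)pyridazine, via sodium alkoxide 10 (not isolated)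
Conditions: NaH (1.05 equiv), THF, 0 °C; then 9, 0 °C → rt
Reagents that add atoms: none
Why: SNAr (addition–elimination) at C3 of the chlorodiazine, activated by the ring nitrogens and the alkynyl group at C6; the C–O bond at the stereocentre is not broken, so both centres are retained.

**Step 6**
Reactants: 11 the pyridazinyl ether from step 5
Product: 13 (2S,3S)-2-[3-(benzyloxy)-4,5-dimethoxyphenyl]-7-methoxy-3-methyl-5-(prop-1-yn-1-yl)-2,3-dihydro-1-benzofuran, via diazabicyclooctatriene cycloadduct 12 (not isolated)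
Conditions: 1,3,5-triisopropylbenzene (0.01 M), argon, 230 °C, sealed tube, 24–48 h
Reagents that add atoms: none
Why: Intramolecular inverse-electron-demand Diels–Alder reaction of the diazine (C3/C6) with the tethered terminal alkyne, then retro-Diels–Alder loss of N2, a known entry from 3-(alk-3-ynyloxy)pyridazines to 2,3-dihydrobenzofurans; the O–C–C tether closes the dihydrofuran while the diazine carbons plus the alkyne become ring B (C3–O → C7a, C4–OMe → C7, C6–propynyl → C5), and the two tether stereocentres are spectators.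

**Step 7**
Reactants: 13 the 5-propynyl dihydrobenzofuran
Product: 14 1-[(2S,3S)-2-[3-(benzyloxy)-4,5-dimethoxyphenyl]-7-methoxy-3-methyl-2,3-dihydro-1-benzofuran-5-yl]propane-1,2-dione
Conditions: PdBr2 (5 mol %), CuBr2 (10 mol %), O2 (1 atm), 1,4-dioxane/H2O 5:1, 60 °C
Reagents that add atoms: water, O
Why: Wacker-type oxidation of the internal aryl alkyne to the 1,2-dione (water as oxygen nucleophile, O2 reoxidising palladium through copper); no stereocentre is involved.

**Step 8**
Reactants: 14 the aryl propane-1,2-dione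
Product: 16 (1R,2S)-1-[(2S,3S)-2-[3-(benzyloxy)-4,5-dimethoxyphenyl]-7-methoxy-3-methyl-2,3-dihydro-1-benzofuran-5-yl]propane-1,2-diol, via (S)-hydroxy ketone 15 (not isolated)
Conditions: RuCl[(S,S)-TsDPEN](p-cymene) (2 mol %), HCO2H/Et3N 5:2, DMF, 40 °C
Reagents that add atoms: none
Why: Noyori–Ikariya asymmetric transfer hydrogenation of a 1-arylpropane-1,2-dione: the acetyl carbonyl is reduced first to (S)-15 and the aryl ketone then with the same catalyst-controlled facial sense, giving the anti (1R,2S) diol, the sense being inferred from the model by which the (S,S) catalyst turns benzil into (R,R)-hydrobenzoin and to be confirmed on 16.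

**Step 9**
Reactants: 16 the benzyl-protected diol
Product: 17 (1R,2S)-1-[(2S,3S)-2-(3-hydroxy-4,5-dimethoxyphenyl)-7-methoxy-3-methyl-2,3-dihydro-1-benzofuran-5-yl]propane-1,2-diol (CNP0229216.1)
Conditions: H2 (1 atm), 10% Pd/C, EtOAc, rt
Reagents that add atoms: none
Why: Hydrogenolysis of the aryl benzyl ether under neutral conditions, which leaves the benzylic alcohol, the cyclic benzylic ether and all four stereocentres untouched.

**Compound list**
1 | 3-hydroxy-4,5-dimethoxybenzaldehyde | COc1cc(C=O)cc(O)c1OC | starting material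
2 | 3-(benzyloxy)-4,5-dimethoxybenzaldehyde | COc1cc(C=O)cc(OCc2ccccc2)c1OC | intermediate
3 | (R)-but-3-yn-2-ol | C#C[C@@H](C)O | starting material
4 | (R)-but-3-yn-2-yl methanesulfonate | C#C[C@@H](C)OS(C)(=O)=O | intermediate
5 | (aS)-buta-1,2-dien-1-yl(ethyl)zinc | CC([H])=[C@@]=C([H])[Zn]CC | intermediate (not isolated)
6 | (1S,2S)-1-[3-(benzyloxy)-4,5-dimethoxyphenyl]-2-methylbut-3-yn-1-ol | C#C[C@H](C)[C@H](O)c1cc(OC)c(OC)c(OCc2ccccc2)c1 | intermediate
7 | 3,6-dichloro-4-methoxypyridazine | COc1cc(Cl)nnc1Cl | starting material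
8 | propyne | CC#C | starting material
9 | 3-chloro-4-methoxy-6-(prop-1-yn-1-yl)pyridazine | COc1cc(C#CC)nnc1Cl | intermediate
10 | sodium (1S,2S)-1-[3-(benzyloxy)-4,5-dimethoxyphenyl]-2-methylbut-3-yn-1-olate | C#C[C@H](C)[C@H]([O-])c1cc(OC)c(OC)c(OCc2ccccc2)c1.[Na+] | intermediate (not isolated)
11 | 3-{[(1S,2S)-1-[3-(benzyloxy)-4,5-dimethoxyphenyl]-2-methylbut-3-yn-1-yl]oxy}-4-methoxy-6-(prop-1-yn-1-yl)pyridazine | C#C[C@H](C)[C@H](Oc1nnc(C#CC)cc1OC)c1cc(OC)c(OC)c(OCc2ccccc2)c1 | intermediate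
12 | [4+2] cycloadduct of 11: 2,3-diazabicyclo[2.2.2]octa-2,5,7-triene with the dihydrofuran fused at the O-bearing bridgehead, propynyl on the other bridgehead, configuration at C2 and C3 as in 13 | CC#CC12N=NC3(O[C@H](c4cc(OC)c(OC)c(OCc5ccccc5)c4)[C@@H](C)C3=C1)C(OC)=C2 | intermediate (not isolated)
13 | (2S,3S)-2-[3-(benzyloxy)-4,5-dimethoxyphenyl]-7-methoxy-3-methyl-5-(prop-1-yn-1-yl)-2,3-dihydro-1-benzofuran | COc1cc([C@H]2Oc3c(OC)cc(C#CC)cc3[C@@H]2C)cc(OCc2ccccc2)c1OC | intermediate
14 | 1-[(2S,3S)-2-[3-(benzyloxy)-4,5-dimethoxyphenyl]-7-methoxy-3-methyl-2,3-dihydro-1-benzofuran-5-yl]propane-1,2-dione | COc1cc([C@H]2Oc3c(OC)cc(C(=O)C(C)=O)cc3[C@@H]2C)cc(OCc2ccccc2)c1OC | intermediate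
15 | (S)-1-[(2S,3S)-2-[3-(benzyloxy)-4,5-dimethoxyphenyl]-7-methoxy-3-methyl-2,3-dihydro-1-benzofuran-5-yl]-2-hydroxypropan-1-one | COc1cc([C@H]2Oc3c(OC)cc(C(=O)[C@H](C)O)cc3[C@@H]2C)cc(OCc2ccccc2)c1OC | intermediate (not isolated)
16 | (1R,2S)-1-[(2S,3S)-2-[3-(benzyloxy)-4,5-dimethoxyphenyl]-7-methoxy-3-methyl-2,3-dihydro-1-benzofuran-5-yl]propane-1,2-diol | COc1cc([C@H]2Oc3c(OC)cc([C@@H](O)[C@H](C)O)cc3[C@@H]2C)cc(OCc2ccccc2)c1OC | intermediate
17 | (1R,2S)-1-[(2S,3S)-2-(3-hydroxy-4,5-dimethoxyphenyl)-7-methoxy-3-methyl-2,3-dihydro-1-benzofuran-5-yl]propane-1,2-diol | COc1cc([C@H]2Oc3c(OC)cc([C@@H](O)[C@H](C)O)cc3[C@@H]2C)cc(O)c1OC | target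

**Totals**
Total step count: 9. Longest linear sequence: 7 (steps 1, 3, 5, 6, 7, 8, 9 from compound 1).

**Three steps most likely to fail**

Step 6 is the main risk. The diazine carries two donor oxygens, so the cycloaddition may be slower than thermal loss of the pyridazinone from the benzylic ether. Fallback: lower the diene LUMO with an acyl group and extend the chain afterwards. Set out from 7: aminocarbonylation at C6 (Pd(OAc)2, Xantphos, CO 1 atm, MeNH(OMe)·HCl, Et3N, toluene, 80 °C) gives 6-chloro-N,5-dimethoxy-N-methylpyridazine-3-carboxamide F1. SNAr with alkoxide 10 gives 6-{[(1S,2S)-1-[3-(benzyloxy)-4,5-dimethoxyphenyl]-2-methylbut-3-yn-1-yl]oxy}-N,5-dimethoxy-N-methylpyridazine-3-carboxamide F2. This carboxamide-activated diazine should cyclise at about 150–170 °C through its diazabicyclooctatriene cycloadduct F3 to (2S,3S)-2-[3-(benzyloxy)-4,5-dimethoxyphenyl]-N,7-dimethoxy-N,3-dimethyl-2,3-dihydro-1-benzofuran-5-carboxamide F4. Addition of 1-ethoxyvinyllithium (ethyl vinyl ether, t-BuLi, THF, −78 °C) gives 1-[(2S,3S)-2-[3-(benzyloxy)-4,5-dimethoxyphenyl]-7-methoxy-3-methyl-2,3-dihydro-1-benzofuran-5-yl]-2-ethoxyprop-2-en-1-one F5. Mild acid hydrolysis of the enol ether (1 M HCl, THF) returns to the route at dione 14.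

Step 4 may not discriminate well between the two C–Cl bonds; the C6 preference is argued from electronics and sterics, not demonstrated. Fallback: differentiate the positions by halogen instead of by catalyst. From 7, iodide exchange (NaI, AcCl, MeCN) proceeds through the N-acylpyridazinium at the nitrogen remote from the methoxy-bearing side and swaps the C6 chloride, giving 3-chloro-6-iodo-4-methoxypyridazine F6. Sonogashira coupling with 8 at room temperature (PdCl2(PPh3)2, CuI, Et3N) then occurs only at the C–I bond and returns to 9.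

Step 7 may give ring bromination or simple alkyne hydration on this electron-rich substrate. Fallback: reach the dione in two separate oxidation-state changes. From 13, Markovnikov hydration (Ph3PAuNTf2 2 mol %, wet 1,4-dioxane, 80 °C; water adds at the carbon next to the donor-substituted arene) gives 1-[(2S,3S)-2-[3-(benzyloxy)-4,5-dimethoxyphenyl]-7-methoxy-3-methyl-2,3-dihydro-1-benzofuran-5-yl]propan-1-one F7. Riley oxidation (SeO2, 1,4-dioxane/H2O, 90 °C) of the α-methylene then returns to 14.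

**Further compounds**
F1 | step 6 | 6-chloro-N,5-dimethoxy-N-methylpyridazine-3-carboxamide | COc1cc(C(=O)N(C)OC)nnc1Cl
F2 | step 6 | 6-{[(1S,2S)-1-[3-(benzyloxy)-4,5-dimethoxyphenyl]-2-methylbut-3-yn-1-yl]oxy}-N,5-dimethoxy-N-methylpyridazine-3-carboxamide | C#C[C@H](C)[C@H](Oc1nnc(C(=O)N(C)OC)cc1OC)c1cc(OC)c(OC)c(OCc2ccccc2)c1
F3 | step 6 | diazabicyclooctatriene cycloadduct of F2 (not isolated) | CON(C)C(=O)C12N=NC3(O[C@H](c4cc(OC)c(OC)c(OCc5ccccc5)c4)[C@@H](C)C3=C1)C(OC)=C2
F4 | step 6 | (2S,3S)-2-[3-(benzyloxy)-4,5-dimethoxyphenyl]-N,7-dimethoxy-N,3-dimethyl-2,3-dihydro-1-benzofuran-5-carboxamide | COc1cc([C@H]2Oc3c(OC)cc(C(=O)N(C)OC)cc3[C@@H]2C)cc(OCc2ccccc2)c1OC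
F5 | step 6 | 1-[(2S,3S)-2-[3-(benzyloxy)-4,5-dimethoxyphenyl]-7-methoxy-3-methyl-2,3-dihydro-1-benzofuran-5-yl]-2-ethoxyprop-2-en-1-one | COc1cc([C@H]2Oc3c(OC)cc(C(=O)C(=C)OCC)cc3[C@@H]2C)cc(OCc2ccccc2)c1OC
F6 | step 4 | 3-chloro-6-iodo-4-methoxypyridazine | COc1cc(I)nnc1Cl
F7 | step 7 | 1-[(2S,3S)-2-[3-(benzyloxy)-4,5-dimethoxyphenyl]-7-methoxy-3-methyl-2,3-dihydro-1-benzofuran-5-yl]propan-1-one | COc1cc([C@H]2Oc3c(OC)cc(C(=O)CC)cc3[C@@H]2C)cc(OCc2ccccc2)c1OC
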